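(Readings and results come from a simulation with constants of no real substance; scatter was added.)

The north and north-west runs charge the same amounts, cZ 0.25 M, cL 0.050 M and 0.95 equiv of E, and differ in Q, 1.3 mol% against 3 mol%. The south-east run has more L, so it stays out of this comparison.

the same everywhere: Z 0.25 M
- north: E 0.95 equiv; L 0.050 M; Q 1.3 mol%; run made earlier
- north-west: E 0.95 equiv; L 0.050 M; Q 3 mol%; run made earlier
- south-east: E 0.95 equiv; L 0.10 M; Q 2 mol%; run made earlier
- flask: E 0.950 equiv; L 0.0500 M; Q 2 mol%

- north (time / min: G / %, Z / %): 0.500: 5, 95; 1.33: 13, 82; 2.50: 18, 74; 4.00: 24, 64; 5.00: 27, 63; 8.00: 38, 47; 10.0: 38, 43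
- north-west (time / min: G / %, Z / %): 0.667: 12, 87; 1.00: 18, 78; 1.50: 26, 74; 2.50: 30, 58; 4.00: 38, 54; 6.00: 47, 42; 10.0: 52, 33
- south-east (time / min: G / %, Z / %): 0.667: 7, 87; 1.33: 15, 75; 2.50: 25, 62; 5.00: 36, 45; 10.0: 44, 37

(readings scatter by 2 percentage points)

* factor on the rate of making G when 30% of the Z are converted if Q is charged twice over
* factor on the rate when 30% of the Z are converted if Q is charged at 0.2 mol% instead



We work in powers of ten. The two loadings lie 0.363 apart on that scale. We define the apparent order in Q as the log distance between the two runs' times to one level, divided by this loading distance; below is the mean over the matching rows. This treats a time to a level as the inverse of a rate.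

Reading the tables against each other, G stands at 18% after 2.50 min in the north run and after 1.00 min in the north-west run, a log distance of 0.398. Z stands at 74% after 2.50 min and 1.50 min, a distance of 0.222. G first reaches 38% after 8.00 min and 4.00 min, a distance of 0.301.

Singly, these rows give orders from 0.612 to 1.10, on readings that scatter by 2 percentage points. Their mean gives 0.845.

For the flask at 2 mol%, we multiply the log distance in Q by this order. Doubling gives a factor of 1.80, and going to 0.2 mol% gives 0.143, both reached beyond the tested loadings.

The forecast, holding that “Q's order is clearly below one”, gives 1.6 on doubling, lower than our 1.80, and 0.2 at 0.2 mol%, higher than our 0.143.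

The flask gives 1.87 on doubling and 0.131 at 0.2 mol%. As orders these are 0.904 for doubling and 0.884 for the 0.2 mol% flask, both higher than our 0.845 and inside the spread of our rows.

    Z + E + Q → Q + G (k = 140 /M²/min)
    2 Q → X (k = 14.0 /M/min)
    Z + L → D (k = 0.770 /M/min)

In the flask, Z is used by the step with E and Q 4.3 times as fast as by the step with L at the start, and 2.7 times as fast at 15.0 min. At that time the flask holds G 52.2% and D 15.4% of the Z charged.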